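**Retrosynthetic overview**
- The 8-ester C–O bond is cut last: acyl-radical transfer from an aldehyde to the 7-hydroxy-5,8-quinone form of the flavone, so the three phenols never have to be differentiated.
- The 7-oxygen comes from the flavone-5,8-quinone by nucleophilic epoxidation and isomerisation.
- Key cut, C4–C4a: an acyl radical carrying all the B- and C-ring carbons adds to a C2-symmetric dimethoxy-p-quinone. The quinone supplies O-5, O-8, the 6-OMe and an 8a-OMe leaving group.
- Ring order: the A ring (quinone) and B ring (aryl ether) are bought preformed. Only the pyranone C ring is built, by O1 closure at the quinone oxidation level.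
- The acyl-radical precursor is a β-chloro-α-methoxy enal made in two steps from the aryl ether.

Assumption: the target has no stereocentre, so no enantiocontrol is needed; the alkene geometry of 6 and 7 is lost on cyclisation.

**Step 1**
Reactants: 1, p-benzoquinone
Product: 2, 2,5-dimethoxy-1,4-benzoquinone
Conditions: MeOH, anhydrous ZnCl2, 50 °C; 3 equiv of 1 (excess acts as oxidant); product crystallises out
Reagents that add atoms: methanol, CO
Why: Lewis-acid-promoted conjugate addition of methanol and re-oxidation by excess quinone, twice (oxidative methoxylation), gives the 2,5-isomer; no stereocentre.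

**Step 2**
Reactants: 3, anisole; 4, methoxyacetyl chloride
Product: 5, 2-methoxy-1-(4-methoxyphenyl)ethan-1-one
Conditions: AlCl3 (1.2 equiv), CH2Cl2, 0 °C to rt
Reagents that add atoms: methoxyacetyl chloride (4), COCC(Cl)=O
Why: Friedel–Crafts acylation, para-selective on anisole; no stereocentre.

**Step 3**
Reactants: 5
Product: 6, (E)-3-chloro-2-methoxy-3-(4-methoxyphenyl)prop-2-enal (Cl cis to CHO; an E/Z mixture is equally usable)
Conditions: POCl3 (3 equiv), DMF, 0 to 60 °C; then aq. NaOAc, 0 °C
Reagents that add atoms: DMF, CN(C)C=O (formyl carbon); POCl3, O=P(Cl)(Cl)Cl (chlorine); water, O (formyl oxygen on hydrolysis)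
Why: Vilsmeier–Haack–Arnold chloroformylation of an enolisable ketone gives the β-chlorovinyl aldehyde, a true aldehyde with no enol form and a leaving group at the future C2; no stereocentre.

**Step 4 (key step)**
Reactants: 2, 2,5-dimethoxy-1,4-benzoquinone (1.5 equiv); 6, the chloro enal
Product: 7, (E)-3-chloro-1-(3,6-dihydroxy-2,5-dimethoxyphenyl)-2-methoxy-3-(4-methoxyphenyl)prop-2-en-1-one
Conditions: Ph2CO (1 equiv), hν (365 nm, Pyrex), degassed PhH/MeCN, rt; crude kept cold and taken directly into step 5
Reagents that add atoms: none
Why: Benzophenone-mediated photo-Friedel–Crafts acylation of a quinone (Klinger–Kraus reaction): the triplet ketone abstracts the formyl H of 6, the nucleophilic vinylic acyl radical (no decarbonylation) adds to the unsubstituted carbon of C2-symmetric 2 (the site attacked in Fieser-type radical alkylations of 2,5-dioxygenated quinones), and H-return plus enolisation gives the acylhydroquinone; no stereocentre is formed.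

**Step 5**
Reactants: 7
Product: 8, 3,6-dimethoxy-2-(4-methoxyphenyl)-4H-chromene-4,5,8-trione (the flavone-5,8-quinone)
Conditions: CAN (2.2 equiv), MeCN/H2O 3:1, 0 °C, 10 min; then NaOAc to pH ~5, 45 °C
Reagents that add atoms: water, O (becomes ring O1)
Why: CAN oxidation to the acylquinone removes the ortho phenol that would close the wrong pyranone; water then hydrolyses the doubly activated vinylogous-ester OMe (β to both the ring and side-chain carbonyls), and the resulting hydroxyquinone oxygen closes the ring by 6-endo addition–elimination on the β-chlorovinyl ketone (standard chromone closure), while the singly activated 6-OMe survives.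

**Step 6**
Reactants: 8
Product: 9, 7-hydroxy-3,6-dimethoxy-2-(4-methoxyphenyl)-4H-chromene-4,5,8-trione
Conditions: 30% H2O2 (1.2 equiv), Na2CO3, THF/H2O, 0 °C; then DBU (1.1 equiv), THF, 0 °C to rt; aq. HCl work-up
Reagents that add atoms: hydrogen peroxide, OO
Why: Weitz–Scheffer nucleophilic epoxidation at the only unsubstituted quinone carbon (C7), then base-induced E1cB epoxide opening, which can only expel the epoxide oxygen from C6, gives the 7-hydroxy-6-methoxyquinone; the tetrasubstituted push–pull pyranone alkenes are not epoxidised.

**Step 7**
Reactants: 9; 10, 3-methylbutanal (10 equiv)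
Product: 11, 5,7-dihydroxy-3,6-dimethoxy-2-(4-methoxyphenyl)-4-oxo-4H-chromen-8-yl 3-methylbutanoate (target)
Conditions: degassed PhH, 450 nm LEDs (or sunlight), rt; then imidazole (10 mol %), CH2Cl2, rt
Reagents that add atoms: 3-methylbutanal (10), CC(C)CC=O
Why: Proposed new method: Klinger-type photochemical aldehyde-to-quinone acyl transfer applied to a hydroxy-p-quinone, which is also the 5-hydroxy-7,8-o-quinone tautomer (the classical Klinger substrate class); the excited quinone abstracts the formyl H of 10, the isovaleryl radical (slow decarbonylation) recombines on a quinone oxygen because no ring carbon is free, and retention of the 5-OH···O=C4 hydrogen bond plus imidazole-catalysed 7-to-8 acyl migration onto the less acidic oxygen should funnel the monoester to the 8-isovalerate; the closest known chemistry is the photo-formation of catechol and hydroquinone monoesters from phenanthrenequinone or chloranil with aldehydes; visible light avoids photo-Fries reaction of the product.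

**Compound list**
1 | p-benzoquinone | O=C1C=CC(=O)C=C1 | starting material
2 | 2,5-dimethoxy-1,4-benzoquinone | COC1=CC(=O)C(OC)=CC1=O | intermediate
3 | anisole | COc1ccccc1 | starting material
4 | methoxyacetyl chloride | COCC(Cl)=O | starting material
5 | 2-methoxy-1-(4-methoxyphenyl)ethan-1-one | COCC(=O)c1ccc(OC)cc1 | intermediate
6 | (E)-3-chloro-2-methoxy-3-(4-methoxyphenyl)prop-2-enal | O=C/C(OC)=C(\Cl)c1ccc(OC)cc1 | intermediate
7 | (E)-3-chloro-1-(3,6-dihydroxy-2,5-dimethoxyphenyl)-2-methoxy-3-(4-methoxyphenyl)prop-2-en-1-one | COc1cc(O)c(OC)c(C(=O)/C(OC)=C(\Cl)c2ccc(OC)cc2)c1O | intermediate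
8 | 3,6-dimethoxy-2-(4-methoxyphenyl)-4H-chromene-4,5,8-trione | COC1=CC(=O)C2=C(C1=O)C(=O)C(OC)=C(O2)c1ccc(OC)cc1 | intermediate
9 | 7-hydroxy-3,6-dimethoxy-2-(4-methoxyphenyl)-4H-chromene-4,5,8-trione | COC1=C(O)C(=O)C2=C(C1=O)C(=O)C(OC)=C(O2)c1ccc(OC)cc1 | intermediate
10 | 3-methylbutanal | CC(C)CC=O | starting material
11 | 5,7,8-trihydroxy-3,6,4'-trimethoxyflavone 8-isovalerate | COc1ccc(-c2oc3c(OC(=O)CC(C)C)c(O)c(OC)c(O)c3c(=O)c2OC)cc1 | target

**Totals**
Total steps: 7. Longest linear sequence: 6 (3 → 5 → 6 → 7 → 8 → 9 → 11).

**Three steps most likely to fail, with fallbacks**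
- **Step 7** (the acyl radical may go to O-5, or the photoreaction may be inefficient). Fallback: reduce 9 with Na2S2O4 to the 5,7,8-triol and install the ester ionically with isovaleryl chloride (1 equiv) and base, relying on 7-to-8 acyl migration under thermodynamic control.
- **Step 4** (the methoxyquinone may be a poor partner, O-acylation may compete, or the ortho phenol of 7 may displace chloride early and give the isomeric chromone). Fallback: photoacylate 2 with methoxyacetaldehyde instead (simple aldehyde, no leaving group). Then C-aroylate the ketone enolate (excess LiHMDS) with 4-methoxybenzoyl chloride, made from anisole and oxalyl chloride/AlCl3, to give the 1,3-diketone. CAN oxidation then closes the pyranone by the same OMe displacement to give 8.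
- **Step 6** (hydroperoxide may displace the 6-OMe or open the pyranone instead of epoxidising). Fallback: Thiele–Winter acetoxylation of 8 (Ac2O, BF3·OEt2) to the 5,7,8-triacetoxyflavone, then methanolysis and Ag2O or air oxidation to 9.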